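The 13-membered carbocycle (ring atoms C1 = CH–OAc, C2, C3(Me)=C4, C5, C6, C7(Me)(OH), C8=C9, C10(iPr), C11, C12, C13(Me)(CHO)) is opened between C10 and C11. The C7 carbinol / E-C8=C9 / C10 stereocentre array is the signature of an anti-SN2′ opening of a C7–C8 oxirane. An acyclic, nerol-derived (7R,8S,9Z)-vinyl oxirane carrying a terminal vinyl group on C13 (C11=C12) is therefore hydroborated at C11 and the alkyl group is passed through copper to C10. One operation closes the ring, frees the C7 hydroxyl, sets the E-alkene and creates C10 by 1,3-chirality transfer.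

Key step: step 15

Remarks:
- Locants C1–C13 of the target ring are used for all intermediates; nerol C1, C2, C3, C7 and C8 become C9, C8, C7, C3 and C2.
- Assumption: the iridium-catalysed tert-(hydroxy)prenylation gives the anti (C1-OH/CH2OH) adduct, and the (S)-Tol-BINAP antipode is taken to deliver 13R (otherwise the (R)-ligand is used). C1 is re-set in steps 8 and 9, so only the sense at C13 matters.
- PMB = 4-methoxybenzyl, TBS = tert-butyldimethylsilyl, 9-BBN = 9-borabicyclo[3.3.1]nonane.

Step 1
Reactants: 1 nerol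
Product: 2 neryl PMB ether
Conditions: NaH, 4-methoxybenzyl chloride, n-Bu4NI (cat.), THF/DMF, 0 °C to rt
Reagents that add atoms: 4-methoxybenzyl chloride, COc1ccc(CCl)cc1
Why: Williamson etherification of the allylic alkoxide should give an ether that is inert up to step 11 and is later removed oxidatively without touching silyl ethers; no stereocentre is involved.

Step 2
Reactants: 2 neryl PMB ether
Product: 4 (2E,6Z)-8-(PMB-oxy)-2,6-dimethylocta-2,6-dienal, via allylic alcohol 3 (not isolated)
Conditions: SeO2 (0.3 equiv), t-BuOOH (3 equiv), salicylic acid (0.1 equiv), CH2Cl2, rt; crude mixture then MnO2, CH2Cl2, rt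
Reagents that add atoms: tert-butyl hydroperoxide, CC(C)(C)OO
Why: Catalytic SeO2 allylic oxidation (ene reaction, then [2,3]-sigmatropic shift) should hydroxylate the (E)-methyl group of the remote, electron-richer trisubstituted alkene (the 2,3-alkene is deactivated by the allylic ether), and MnO2 should converge the alcohol/aldehyde mixture to the (E)-enal that carries the future C2.

Step 3
Reactants: 4 (2E,6Z)-enal
Product: 5 PMB ether of (2Z,6E)-3,7-dimethylnona-2,6,8-trien-1-ol
Conditions: Ph3PCH3Br, KOtBu, THF, 0 °C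
Reagents that add atoms: methyltriphenylphosphonium bromide, C[P+](c1ccccc1)(c1ccccc1)c1ccccc1.[Br-]
Why: Wittig methylenation of the enal should add the future C1 as a terminal vinyl carbon and leave the E-geometry of C3=C4 untouched.

Step 4
Reactants: 5 triene PMB ether
Product: 7 (3E,7Z)-9-(PMB-oxy)-3,7-dimethylnona-3,7-dien-1-ol, via alkyl-9-BBN 6 (not isolated)
Conditions: 9-BBN (1.1 equiv), THF, 0 °C to rt; then NaOH, H2O2, 0 °C
Reagents that add atoms: hydrogen peroxide, OO
Why: Hydroboration–oxidation: 9-BBN should add boron only to the terminal CH2 of the monosubstituted end of the diene (trisubstituted alkenes react far more slowly), giving the homoallylic alcohol with C1–OH and the E-C3=C4 alkene retained.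

Step 5
Reactants: 7 homoallylic alcohol
Product: 8 (3E,7Z)-9-(PMB-oxy)-3,7-dimethylnona-3,7-dienal
Conditions: Dess–Martin periodinane, NaHCO3, CH2Cl2, 0 °C; used crude
Reagents that add atoms: none
Why: Buffered Dess–Martin oxidation of the primary alcohol should give the β,γ-unsaturated aldehyde under neutral conditions that do not move C3=C4 into conjugation; no stereocentre is involved.

Step 6
Reactants: 8 β,γ-unsaturated aldehyde; 9 isoprene monoxide (racemic, 3 equiv)
Product: 10 (1R,13R)-diol
Conditions: [Ir(cod)Cl]2 (2.5 mol%), (S)-Tol-BINAP (5 mol%), 4-cyano-3-nitrobenzoic acid (10 mol%), K3PO4 (5 mol%), 2-propanol (2 equiv), THF, 60 °C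
Reagents that add atoms: none
Why: Iridium-catalysed transfer-hydrogenative carbonyl tert-(hydroxy)prenylation from the aldehyde oxidation level: 2-propanol should act as terminal reductant (becoming acetone), the catalyst should open 9 to a (hydroxymethyl)(methyl)-substituted allyliridium species (its stereocentre is erased) and join it to 8 at the tertiary allyl terminus through a closed chair transition state, so that C1–C13 and the quaternary centre form together, the chiral bisphosphine setting 13R (C1 is expected as 1R and is corrected in steps 8 and 9).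

Step 7
Reactants: 10 (1R,13R)-diol
Product: 11 primary TBS ether of 10
Conditions: TBSCl (1.05 equiv), imidazole, CH2Cl2, 0 °C
Reagents that add atoms: tert-butyldimethylsilyl chloride, CC(C)(C)[Si](C)(C)Cl
Why: Silylation should select the primary neopentyl hydroxyl over the secondary hydroxyl flanked by the quaternary carbon, masking the future aldehyde carbon.

Step 8
Reactants: 11 primary TBS ether
Product: 12 (13R)-C1 ketone
Conditions: Dess–Martin periodinane, CH2Cl2, 0 °C to rt
Reagents that add atoms: none
Why: Dess–Martin oxidation under mild conditions should give the β,γ-unsaturated ketone without moving C3=C4 into conjugation, erasing the mis-set C1 centre while C13 (no α-hydrogen) cannot epimerise.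

Step 9
Reactants: 12 (13R)-C1 ketone
Product: 13 (1S,13R)-alcohol
Conditions: (R)-2-methyl-CBS-oxazaborolidine (0.5 equiv), catecholborane (2 equiv), toluene, −78 to −40 °C; aqueous NaOH work-up
Reagents that add atoms: none
Why: Corey–Bakshi–Shibata reduction: with the quaternary C13 as the large and C2H2 as the small substituent, the (R)-catalyst should deliver hydride to the face that gives 1S under catalyst control, and catecholborane should leave the alkenes untouched.

Step 10
Reactants: 13 (1S,13R)-alcohol
Product: 14 (1S,13R)-bis-TBS ether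
Conditions: TBSOTf, 2,6-lutidine, CH2Cl2, −78 to 0 °C
Reagents that add atoms: tert-butyldimethylsilyl trifluoromethanesulfonate, CC(C)(C)[Si](C)(C)OS(=O)(=O)C(F)(F)F
Why: Silyl triflate silylation should protect the hindered secondary hydroxyl so that both East oxygens survive the base and organometallic steps that follow.

Step 11
Reactants: 14 bis-TBS PMB ether
Product: 15 (7Z)-allylic alcohol
Conditions: DDQ, CH2Cl2/pH 7 buffer, 0 °C
Reagents that add atoms: none
Why: Oxidative cleavage of the PMB ether by DDQ (hydride abstraction, then hydrolysis of the oxocarbenium ion) should free the C9 allylic alcohol and leave the silyl ethers and alkenes intact.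

Step 12
Reactants: 15 (7Z)-allylic alcohol
Product: 16 (7R,8S)-epoxy alcohol
Conditions: Ti(OiPr)4 (20 mol%), L-(+)-diethyl tartrate (24 mol%), t-BuOOH, 4 Å molecular sieves, CH2Cl2, −20 °C
Reagents that add atoms: tert-butyl hydroperoxide, CC(C)(C)OO
Why: Sharpless asymmetric epoxidation should epoxidise only the allylic-alcohol alkene; as with nerol, L-(+)-tartrate should give the (2S,3R)-oxiranemethanol, that is the cis-oxirane with 7R and 8S, under reagent control.

Step 13
Reactants: 16 (7R,8S)-epoxy alcohol
Product: 17 epoxy aldehyde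
Conditions: Dess–Martin periodinane, NaHCO3, CH2Cl2, 0 °C
Reagents that add atoms: none
Why: Buffered Dess–Martin oxidation should give the sensitive α,β-epoxy aldehyde without opening or epimerising the oxirane; it is used directly.

Step 14
Reactants: 17 epoxy aldehyde
Product: 18 (7R,8S,9Z)-vinyl oxirane
Conditions: (2-methylpropyl)triphenylphosphonium bromide, KN(SiMe3)2, THF, −78 to 0 °C
Reagents that add atoms: (2-methylpropyl)triphenylphosphonium bromide, CC(C)C[P+](c1ccccc1)(c1ccccc1)c1ccccc1.[Br-]
Why: A salt-free Wittig reaction of the non-stabilised ylide should give the Z-C9=C10 alkene carrying the isopropyl group, the geometry the key step needs; the oxirane centres are not touched.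

Step 15
Reactants: 18 (7R,8S,9Z)-vinyl oxirane
Product: 20 bis-TBS macrocycle (1S,3E,7R,8E,10S,13R), via alkyl-9-BBN 19 (not isolated)
Conditions: 9-BBN (1.05 equiv), THF, rt; KOtBu (1.0 equiv); then slow addition (12 h) to CuOAc (20 mol%) in THF (final 2 mM), 40 °C; H2O work-up
Reagents that add atoms: none
Why: Proposed new method: 9-BBN should add only to the monosubstituted C11=C12 alkene, KOtBu should turn the B-alkyl-9-BBN 19 into a borate that hands the primary C11 alkyl group to monovalent copper, and the alkylcopper species should coordinate C9=C10 anti to the C8–O bond, open the oxirane by oxidative addition to a C10-bound trivalent copper allyl alkoxide and form C10–C11 by reductive elimination. The closest known reaction types are the copper-catalysed γ-selective, anti-stereospecific allyl–alkyl coupling of alkyl-9-BBN reagents with (Z)-allylic phosphates and the anti-SN2′ alkylation of acyclic (Z)-vinyl oxiranes by alkyl cuprates; neither has been shown as a ring closure or with an alkylborane on a vinyl oxirane. The 13-membered carbocycle closes in an endo mode, the whole C8–C9–C10 allyl unit ending inside the ring. C10 is set by 1,3-chirality transfer from C8: anti attack on the (8S,9Z) substrate in the s-trans conformer (the s-cis conformer is excluded by A(1,3) strain between C7 and the isopropyl group) should give 10S and the E-C8=C9 alkene, while C7 keeps its oxygen and configuration. The step needs chemoselective hydroboration (steric preference of 9-BBN for the terminal vinyl group over the Z-disubstituted and trisubstituted alkenes), γ- over α-attack (the α-carbon is flanked by quaternary C7) and cyclisation over oligomerisation (slow addition, high dilution).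

Step 16
Reactants: 20 bis-TBS macrocycle
Product: 21 macrocyclic triol
Conditions: TBAF (3 equiv), THF, rt to 45 °C
Reagents that add atoms: none
Why: Fluoride-mediated desilylation should remove both silyl ethers without affecting the tertiary allylic alcohol or the alkenes.

Step 17
Reactants: 21 macrocyclic triol
Product: 22 β-hydroxy aldehyde
Conditions: TEMPO (0.2 equiv), PhI(OAc)2 (1.2 equiv), CH2Cl2, rt
Reagents that add atoms: none
Why: Oxoammonium (TEMPO) oxidation should select the primary alcohol over the hindered secondary and the tertiary hydroxyls, and the aldehyde on quaternary C13 can neither epimerise nor eliminate.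

Step 18
Reactants: 22 β-hydroxy aldehyde
Product: 23 target CNP0106239.1
Conditions: Ac2O, pyridine, DMAP (cat.), CH2Cl2, 0 °C to rt
Reagents that add atoms: acetic anhydride, CC(=O)OC(C)=O
Why: DMAP-catalysed acetylation should esterify the secondary C1 hydroxyl only, the tertiary C7 hydroxyl being unreactive under these mild conditions.

Compound list
1 | nerol, (2Z)-3,7-dimethylocta-2,6-dien-1-ol | CC(C)=CCC/C(C)=C\CO | starting material
2 | neryl 4-methoxybenzyl ether | CC(C)=CCC/C(C)=C\COCc1ccc(OC)cc1 | intermediate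
3 | (2E,6Z)-8-[(4-methoxybenzyl)oxy]-2,6-dimethylocta-2,6-dien-1-ol | OC/C(C)=C/CC/C(C)=C\COCc1ccc(OC)cc1 | intermediate
4 | (2E,6Z)-8-[(4-methoxybenzyl)oxy]-2,6-dimethylocta-2,6-dienal | O=C/C(C)=C/CC/C(C)=C\COCc1ccc(OC)cc1 | intermediate
5 | (2Z,6E)-3,7-dimethylnona-2,6,8-trien-1-yl 4-methoxybenzyl ether | C=C/C(C)=C/CC/C(C)=C\COCc1ccc(OC)cc1 | intermediate
6 | 9-{(3E,7Z)-9-[(4-methoxybenzyl)oxy]-3,7-dimethylnona-3,7-dien-1-yl}-9-borabicyclo[3.3.1]nonane | B1(CC/C(C)=C/CC/C(C)=C\COCc3ccc(OC)cc3)C2CCCC1CCC2 | intermediate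
7 | (3E,7Z)-9-[(4-methoxybenzyl)oxy]-3,7-dimethylnona-3,7-dien-1-ol | OCC/C(C)=C/CC/C(C)=C\COCc1ccc(OC)cc1 | intermediate
8 | (3E,7Z)-9-[(4-methoxybenzyl)oxy]-3,7-dimethylnona-3,7-dienal | O=CC/C(C)=C/CC/C(C)=C\COCc1ccc(OC)cc1 | intermediate
9 | isoprene monoxide, racemic 2-methyl-2-vinyloxirane | CC1(C=C)CO1 | starting material
10 | (2R,3R,5E,9Z)-2-ethenyl-11-[(4-methoxybenzyl)oxy]-2,5,9-trimethylundeca-5,9-diene-1,3-diol (1R,13R in target numbering) | C=C[C@](C)(CO)[C@H](O)C/C(C)=C/CC/C(C)=C\COCc1ccc(OC)cc1 | intermediate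
11 | (2R,3R,5E,9Z)-1-[(tert-butyldimethylsilyl)oxy]-2-ethenyl-11-[(4-methoxybenzyl)oxy]-2,5,9-trimethylundeca-5,9-dien-3-ol | C=C[C@](C)(CO[Si](C)(C)C(C)(C)C)[C@H](O)C/C(C)=C/CC/C(C)=C\COCc1ccc(OC)cc1 | intermediate
12 | (2R,5E,9Z)-1-[(tert-butyldimethylsilyl)oxy]-2-ethenyl-11-[(4-methoxybenzyl)oxy]-2,5,9-trimethylundeca-5,9-dien-3-one | C=C[C@](C)(CO[Si](C)(C)C(C)(C)C)C(=O)C/C(C)=C/CC/C(C)=C\COCc1ccc(OC)cc1 | intermediate
13 | (2R,3S,5E,9Z)-1-[(tert-butyldimethylsilyl)oxy]-2-ethenyl-11-[(4-methoxybenzyl)oxy]-2,5,9-trimethylundeca-5,9-dien-3-ol (1S,13R in target numbering) | C=C[C@](C)(CO[Si](C)(C)C(C)(C)C)[C@@H](O)C/C(C)=C/CC/C(C)=C\COCc1ccc(OC)cc1 | intermediate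
14 | (2R,3S,5E,9Z)-1,3-bis[(tert-butyldimethylsilyl)oxy]-2-ethenyl-2,5,9-trimethylundeca-5,9-dien-11-yl 4-methoxybenzyl ether | C=C[C@](C)(CO[Si](C)(C)C(C)(C)C)[C@@H](O[Si](C)(C)C(C)(C)C)C/C(C)=C/CC/C(C)=C\COCc1ccc(OC)cc1 | intermediate
15 | (2Z,6E,9S,10R)-9,11-bis[(tert-butyldimethylsilyl)oxy]-10-ethenyl-3,7,10-trimethylundeca-2,6-dien-1-ol | C=C[C@](C)(CO[Si](C)(C)C(C)(C)C)[C@@H](O[Si](C)(C)C(C)(C)C)C/C(C)=C/CC/C(C)=C\CO | intermediate
16 | {(2S,3R)-3-[(3E,6S,7R)-6,8-bis[(tert-butyldimethylsilyl)oxy]-7-ethenyl-4,7-dimethyloct-3-en-1-yl]-3-methyloxiran-2-yl}methanol (7R,8S in target numbering) | C=C[C@](C)(CO[Si](C)(C)C(C)(C)C)[C@@H](O[Si](C)(C)C(C)(C)C)C/C(C)=C/CC[C@@]1(C)O[C@H]1CO | intermediate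
17 | (2R,3R)-3-[(3E,6S,7R)-6,8-bis[(tert-butyldimethylsilyl)oxy]-7-ethenyl-4,7-dimethyloct-3-en-1-yl]-3-methyloxirane-2-carbaldehyde (same spatial arrangement at the oxirane as in 16) | C=C[C@](C)(CO[Si](C)(C)C(C)(C)C)[C@@H](O[Si](C)(C)C(C)(C)C)C/C(C)=C/CC[C@@]1(C)O[C@H]1C=O | intermediate
18 | (2R,3S)-2-[(3E,6S,7R)-6,8-bis[(tert-butyldimethylsilyl)oxy]-7-ethenyl-4,7-dimethyloct-3-en-1-yl]-2-methyl-3-[(1Z)-3-methylbut-1-en-1-yl]oxirane (7R,8S,9Z in target numbering) | C=C[C@](C)(CO[Si](C)(C)C(C)(C)C)[C@@H](O[Si](C)(C)C(C)(C)C)C/C(C)=C/CC[C@@]1(C)O[C@H]1/C=C\C(C)C | intermediate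
19 | B-alkyl-9-BBN from 18, boron on C11 | B1(CC[C@](C)(CO[Si](C)(C)C(C)(C)C)[C@@H](O[Si](C)(C)C(C)(C)C)C/C(C)=C/CC[C@@]3(C)O[C@H]3/C=C\C(C)C)C2CCCC1CCC2 | intermediate
20 | 13-membered carbocycle (1S,3E,7R,8E,10S,13R, target numbering) with C1–OTBS, C13–CH2OTBS and free C7–OH | CC(C)(C)[Si](C)(C)O[C@H]1C/C(C)=C/CC[C@@](C)(O)/C=C/[C@H](C(C)C)CC[C@]1(C)CO[Si](C)(C)C(C)(C)C | intermediate
21 | macrocyclic triol (1S,3E,7R,8E,10S,13R): C1–OH, C7–OH, C13–CH2OH | O[C@H]1C/C(C)=C/CC[C@@](C)(O)/C=C/[C@H](C(C)C)CC[C@]1(C)CO | intermediate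
22 | macrocyclic β-hydroxy aldehyde (1S,3E,7R,8E,10S,13S): C1–OH, C7–OH, C13–CHO | O[C@H]1C/C(C)=C/CC[C@@](C)(O)/C=C/[C@H](C(C)C)CC[C@]1(C)C=O | intermediate
23 | CNP0106239.1, the C1 acetate of 22 | CC(=O)O[C@H]1C/C(C)=C/CC[C@@](C)(O)/C=C/[C@H](C(C)C)CC[C@]1(C)C=O | target

Total step count: 18
Longest linear sequence: 18 steps (from nerol)

Steps most likely to fail

Step 15 (Proposed new method). The boron-to-copper transfer or the anti-SN2′ ring closure may be slower than oligomerisation, direct SN2 opening or reduction of the oxirane, or the hydroboration may not discriminate the alkenes cleanly. The fallback sets out from 14, comes back at 20, uses only known reaction types and closes the ring at C8=C9 instead. Hydroboration of 14 with 9-BBN should give the alkyl-9-BBN F1 (not isolated). F1 is coupled intermolecularly with (Z)-1-chloro-4-methylpent-2-ene under the established copper-catalysed enantioselective γ-selective allyl–alkyl coupling (CuOTf, DTBM-SEGPHOS antipode chosen for 10S, KOMe). This should give the branched coupling product F2, which already holds the C10–C11 bond, the 10S centre and a vinyl group at C9. DDQ should then free the allylic alcohol F3, and Sharpless epoxidation with L-(+)-diethyl tartrate should give the epoxy alcohol F4. Iodination (I2, PPh3, imidazole) should give the epoxy iodide F5, and zinc-mediated reductive opening (Zn, EtOH, reflux) should give the (7R)-tertiary vinyl carbinol F6. Ring-closing metathesis of the two terminal vinyl groups (second-generation Grubbs catalyst RuCl2(=CHPh)(PCy3)(SIMes), CH2Cl2, 40 °C, 1 mM) should then give 20; any Z isomer would be removed by chromatography.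

Step 6. The β,γ-unsaturated aldehyde may isomerise into conjugation under the warm, weakly basic conditions, or the iridium catalyst may give low conversion or poor enantiofacial control with this substrate. The fallback sets out from 8 and 9 and comes back at 10; it replaces the allyliridium addition by an acid-catalysed allylboration at low temperature. Isoprene monoxide 9 is converted by copper-catalysed SN2′ borylation (CuCl, Xantphos, KOtBu, B2pin2, MeOH, THF) into the (E)-allylboronate F7. Chiral phosphoric acid-catalysed allylboration of crude 8 with F7 (TRIP antipode chosen for 13R, toluene, −30 °C) through a closed chair transition state should give 10 after aqueous work-up.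

Step 17. Oxidation of the neopentyl primary alcohol may be slow, so that the secondary alcohol or the tertiary allylic alcohol is attacked competitively. The fallback sets out from 20 and comes back at 22; it replaces chemoselective oxidation by staged deprotection. Selective cleavage of the less hindered primary silyl ether (HF·pyridine, pyridine, THF, 0 °C) should give the primary alcohol F8. Dess–Martin oxidation should give the silyl-protected aldehyde F9, and TBAF buffered with acetic acid should remove the remaining secondary silyl ether to give 22.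

Further compounds
F1 | step 15 | B-alkyl-9-BBN from 14, boron on C11 | B1(CC[C@](C)(CO[Si](C)(C)C(C)(C)C)[C@@H](O[Si](C)(C)C(C)(C)C)C/C(C)=C/CC/C(C)=C\COCc3ccc(OC)cc3)C2CCCC1CCC2
F2 | step 15 | (10S)-branched coupling product, PMB ether with C10(isopropyl)–CH=CH2 | C=C[C@H](C(C)C)CC[C@](C)(CO[Si](C)(C)C(C)(C)C)[C@@H](O[Si](C)(C)C(C)(C)C)C/C(C)=C/CC/C(C)=C\COCc1ccc(OC)cc1
F3 | step 15 | (7Z)-allylic alcohol from F2 | C=C[C@H](C(C)C)CC[C@](C)(CO[Si](C)(C)C(C)(C)C)[C@@H](O[Si](C)(C)C(C)(C)C)C/C(C)=C/CC/C(C)=C\CO
F4 | step 15 | (7R,8S)-epoxy alcohol from F3 | C=C[C@H](C(C)C)CC[C@](C)(CO[Si](C)(C)C(C)(C)C)[C@@H](O[Si](C)(C)C(C)(C)C)C/C(C)=C/CC[C@@]1(C)O[C@H]1CO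
F5 | step 15 | (7R,8R)-epoxy iodide from F4 | C=C[C@H](C(C)C)CC[C@](C)(CO[Si](C)(C)C(C)(C)C)[C@@H](O[Si](C)(C)C(C)(C)C)C/C(C)=C/CC[C@@]1(C)O[C@H]1CI
F6 | step 15 | (7R)-tertiary vinyl carbinol, diene for ring-closing metathesis | C=C[C@H](C(C)C)CC[C@](C)(CO[Si](C)(C)C(C)(C)C)[C@@H](O[Si](C)(C)C(C)(C)C)C/C(C)=C/CC[C@@](C)(O)C=C
F7 | step 6 | (E)-2-methyl-4-(4,4,5,5-tetramethyl-1,3,2-dioxaborolan-2-yl)but-2-en-1-ol | OC/C(C)=C/CB1OC(C)(C)C(C)(C)O1
F8 | step 17 | macrocyclic primary alcohol with C1–OTBS retained | CC(C)(C)[Si](C)(C)O[C@H]1C/C(C)=C/CC[C@@](C)(O)/C=C/[C@H](C(C)C)CC[C@]1(C)CO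
F9 | step 17 | macrocyclic aldehyde with C1–OTBS retained | CC(C)(C)[Si](C)(C)O[C@H]1C/C(C)=C/CC[C@@](C)(O)/C=C/[C@H](C(C)C)CC[C@]1(C)C=O
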